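(The numbers belong to no real substance; no experiment stands behind them.)

Each turnover removes one starting material and one second substrate and gives one product, so, the micromolar catalyst aside, both reagents lose the same amount and their difference stays at its charged value.

    starting material + enzyme ⇌ starting complex (K1 = 6.1 M⁻¹, k1 = 19000 M⁻¹ s⁻¹)
    ternary complex → enzyme + product (k2 = 22000 min⁻¹)
    precatalyst → enzyme (k3 = 0.23 min⁻¹)
    second substrate + starting complex ⇌ ternary complex (K4 = 18 M⁻¹, k4 = 78000 M⁻¹ min⁻¹)

the same everywhere: second substrate 0.134 M; precatalyst 6.7 µM; time 30 min
- violet: starting material 0.0080 M
- green: starting material 0.020 M
- grey: starting material 0.060 M
- teal: starting material 0.20 M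
- ochre: starting material 0.60 M

* [product] at the end for violet, green, grey, teal, ochre, in this order
* how the row runs (falls all the way / hardly changes / falls, then rises / rises, then falls / rises all the way)

- "hardly changes" means that all values lie within two and a half points (for a concentration: within two and a half percent of the largest)
- run time (violet): 30 min

The reckoning works with fractions left: a for starting material and b for second substrate, each of its own charge. The precatalyst delivers enzyme with a half-life of 3.0 min, so the 30 min run counts as 25.7 min of full enzyme. A ternary complex goes on to product with probability 0.835, and the starting complex keeps its binding equilibrium because it falls back far faster than it is captured. The exposure E, 68.3 M⁻¹, is the product of the binding constant of starting material, the forward rate constant with which second substrate captures the starting complex, that probability, the catalyst charge and that time.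

With enzyme free, ln(b/a) equals E times the charge of second substrate minus the charge of starting material. Violet fits this, since its binding constant times starting material is 0.049. There a falls to about 0.0182%, giving 8.00 mM. In teal, where second substrate is the limiting reagent, a cannot fall below 0.330, and the rule gives b as 0.363%.

That is the weak link: in teal the binding constant times starting material starts at 1.22, larger than in violet, so enzyme is not free. Reforged, with K the first binding constant, the rule reads: E = ln(b/a) / (charge difference) − K ln b. Green and grey then give 0.0200 M and 0.0597 M. Teal has b at 1.82%, giving 0.132 M. Ochre has b at 0.0236%, giving 0.134 M, which is more than teal. Set side by side, the reckoned row runs: rises all the way.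

The forecast gives 0.00799 M, 0.01998 M, 0.0597 M, 0.1311 M, 0.1339 M and rises all the way, on the ground: “Product therefore tracks the limiting reagent”. Its teal value lies a little below this reckoning.

The simulation gives 0.00800 M, 0.0200 M, 0.0597 M, 0.131 M, 0.134 M: rises all the way.

In teal, product stood at 56.3% of the starting material charged at 15.0 min and 65.6% at 30.0 min, when b was 2.1% against the hand value 1.82%. In ochre, the exposure scaled to 15.0 min is 28.7 M⁻¹, which puts b at 2.87%; the flask held 3.86%, and by 30.0 min b was 0.032%, a was 78%, and the resting state, starting complex, held 73.9% of the catalyst charged, more than the 26.0% of enzyme.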